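**Early times.** The first readings ask whether a bigger substrate charge buys more target.

| flask | substrate | partner | catalyst | time |
|---|---|---|---|---|
| birch | 0.200 M | 0.500 M | 0.00200 M |  |
| larch | 0.200 M | 1.50 M | 0.00200 M |  |
| elm | 0.200 M | 0.500 M | 0.00300 M |  |
| cedar | 0.600 M | 0.500 M | 0.00200 M |  |
| ash | 1.40 M | 0.500 M | 0.00200 M | 8.6 h |

| birch run: time / h | birch run: [target] / M | larch run: time / h | larch run: [target] / M | elm run: time / h | elm run: [target] / M | cedar run: time / h | cedar run: [target] / M |
|---|---|---|---|---|---|---|---|
| 1.7 | 0.0233 | 1.7 | 0.0521 | 1.7 | 0.0358 | 1.7 | 0.0245 |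
| 3.4 | 0.0382 | 3.4 | 0.0636 | 3.4 | 0.0564 | 3.4 | 0.0402 |
| 5.2 | 0.0476 | 5.2 | 0.0449 | 5.2 | 0.0678 | 5.2 | 0.0487 |
| 6.9 | 0.0526 | 6.9 | 0.0190 | 6.9 | 0.0713 | 6.9 | 0.0561 |
| 8.6 | 0.0552 | 8.6 | 0.0089 | 8.6 | 0.0742 | 8.6 | 0.0590 |

(scatter of a reading: 6 × 10⁻⁴ M)

* reaction order in [substrate] at the outset, round the charge of the birch run, defined at two percent of the substrate turned into target (one fixed amount of target, the same in the runs compared)
* reaction order in [catalyst] at the outset, round the charge of the birch run, defined at two percent of the substrate turned into target
* target in the ash run at 8.6 h, as a share of the substrate charged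

- Overall: substrate + partner -> target, with catalyst as catalyst.
- Constant volume, constant temperature.
- A reading of a species includes what of it is bound.
- An order is taken over about fifteen percent of the charge, up and down.

**Turned round.** Birch holds 27.6% of its substrate as target at 8.6 h. For ash to hold that share, target would have to grow in step with the charge, and cedar over birch would then stand at the charge ratio, 3.00. Dividing their mean rates up to 1.7 h cancels the time and leaves the readings' ratio, 1.05, with a scatter of 0.0374. That is less than the charge ratio by 52.1 standard deviations.

**Carried quantity.** I let the rate follow S/(K+S), where S is [substrate] and K is the half-saturation level (the Michaelis constant), the [substrate] giving half the top rate. The ratio then gives K = 0.0159 M, a reading with a scatter of about 0.0118 M. On this form the local order in substrate is K/(K+S), which for birch is 0.0735.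

**My reckoning.** The factor S/(K+S) is 0.989 for ash and 0.974 for cedar. I assume target follows its formation rate at equal partner and catalyst, and scale cedar's 0.0590 M at 8.6 h by these factors. That gives 0.0599 M for ash, or 4.28% of its charge. Elm over birch at 1.7 h gives an order in catalyst of 1.06.

**Forecast.** The forecast gives an order of 0.07 in substrate, an order of 1.15 in catalyst, higher than mine, and 4.3% for ash, and says of the substrate, “This looks like saturation”.

**Result.** The ash run gives 4.25%, with orders of 0.062 in substrate and 1.1 in catalyst.

    catalyst + substrate ⇌ catalyst-substrate complex, settled at all times (86.60 M⁻¹)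
    catalyst-substrate complex + partner → target + catalyst (19.01 M⁻¹ h⁻¹)
    target → decomposed product (0.04320 h⁻¹)
    target + partner → side product (0.4176 M⁻¹ h⁻¹)

Where two percent of the birch substrate has turned, cedar's rate over birch's is 1.0. At the ash charge, my K leaves 1.12% of the catalyst outside the catalyst-substrate complex, the resting state, at the start.

The runs are simulated for an exercise.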